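(The constants were chosen freely, and the outcome is calculated.)

| flask | starting material | reagent | remark | time |
|---|---|---|---|---|
| north | 10 mM | 11.0 mM | a single well-mixed tank run continuously and read at steady state, 50 h in it on average |  |
| north-west | 10 mM | 11.0 mM | a closed flask charged with all of it at once and left for 50 h | 50 h |
| west | 10 mM | 11.0 mM (fed, over 50.0 h) | all but reagent at the start; reagent goes in evenly over 50.0 h, the run ends at 50 h | 50 h |
| south-west | 10 mM (fed, over 50.0 h) | 11.0 mM | a stirred flask in which starting material is dosed at a steady rate over 50.0 h without added volume, worked up at 50 h | 50 h |

- the set-up with the highest amount of product at the outlet or at the end, in percent of the starting material put in ("none" if the first two lie within 2 percentage points) (north / north-west / west / south-west / none)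
- amount of product at the outlet or at the end, in percent of the starting material put in, north
- amount of product at the outlet or at the end, in percent of the starting material put in, north-west
- amount of product at the outlet or at the end, in percent of the starting material put in, west
- amount of product at the outlet or at the end, in percent of the starting material put in, south-west

- percent here means starting material units held: one homo dimer counts as two
- for a step with 2 of a species take k times the square, and two of it per event
- the stated concentrations are those of everything mixed, before any reaction; amounts are the same in each set-up
- the feed brings no volume worth counting
- run time (north-west): 50 h

    starting material + reagent → product, rate k1*[starting material]^2*[reagent] (k1 = 3110 M⁻² h⁻¹)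
    2 starting material → homo dimer (k2 = 0.00285 M⁻¹ h⁻¹)

1. Take the closed flask, north-west, charged once and then left. Starting material is the limiting reagent, because its 10 mM is a smaller charge than the 11.0 mM of reagent. So you keep the books on starting material.

2. First entry: each turn of the first step takes one starting material and one reagent and makes one product. Second entry: each turn of the second step takes two starting material and no reagent and makes one homo dimer.

3. Both rates carry the square of starting material, so starting material cancels from their ratio and reagent stays in it. Divide them and you get the break-even reagent level, twice k2 over k1, at which both routes take starting material equally fast: 0.00183 mM. This is a selectivity factor with the unit of a concentration. The charge of reagent in north-west stands 6000 times above it, so treat the homo dimer there as a small correction.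

4. In a closed flask charged at once, as north-west is, each product spends one reagent, so you can add up the leak against the fall of reagent:

      homo dimer, each counted as two, as a share of the charge = (break-even level / starting material charged) × ln(reagent charged / reagent left).

   The price per unit of that logarithm is 0.0183%.

5. Close the books. Full use of the starting material leaves 1.00 mM of reagent, and the homo dimer entry then reads 0.0439%. My reckoning stops here: in north-west, product is the charge minus unreacted starting material, less a correction of that size. How much stays unreacted at 50 h is a question of rate, and I leave it open.

6. The forecast names north-west, with 67.8% for north, 85.2% for north-west, 72.2% for west and 66.1% for south-west: “The all-at-once batch keeps both concentrations high early and wins clearly”.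

7. The simulation gives north-west as best, at 85.2%, with north 67.8%, west 72.1% and south-west 66.2%. The forecast stands. In north-west, 15% of the starting material is still there at 50.0 h, and that unreacted charge is the gap to full yield. Reagent left there is 23% of its charge, and the price from step 4 gives 0.0273% of homo dimer; the flask holds 0.0273%.

8. Now charge a neighbour of north-west with 2.8 mM of reagent, which leaves 0.017% of its charge at the end. The same price gives 0.159% of homo dimer. The computed flask holds 0.159%, beside 28.0% of product.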